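Take this flask as two drains in line: starting material empties into a pool of intermediate A and intermediate B, and the pool empties onward towards target.

| flask | starting material | remark | time |
|---|---|---|---|
| dawn | 2 mM | run made earlier |  |
| flask | 1.0 mM |  | 5.0 min |

dawn run (percent of the starting material charged)

| time / s | intermediate B / % | starting material / % | intermediate D / % | intermediate C / % | target / % | intermediate A / % |
|---|---|---|---|---|---|---|
| 10.0 | 1.1 | 91.1 | 0 | 0 | 0 | 8.1 |
| 12.0 | 1.9 | 88.6 | 1.2 | 0 | 0 | 9.3 |
| 20.0 | 2.5 | 82.3 | 0 | 0.6 | 0.2 | 15.2 |
| 30.0 | 3.2 | 74.1 | 0 | 0.2 | 1.0 | 19.6 |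
| 50.0 | 5.0 | 60.8 | 0.7 | 0.7 | 3.6 | 28.7 |
| 60.0 | 5.6 | 55.6 | 0 | 1.4 | 5.4 | 32.6 |

(readings scatter by 0.5 percentage points)



* the species in which most of what was charged as starting material, at 5.0 min sits (intermediate A / intermediate D / starting material / intermediate B / target / intermediate C)
* the largest share itself, whichever of these holds it, in percent of the starting material charged

The dawn run reads 55.6% of starting material at 60.0 s, so the first drain runs at 0.587 min⁻¹ and leaves 5.31% at 5.0 min. Onward stand 6.80% in target, intermediate C and intermediate D together, over an area under the pool curve of 14.6 s of full charge, so 0.279 min⁻¹ is the drain constant, the share of the pool passed onward each minute. At about half the first drain, it is slower, but the two constants are of like size, so I carry both and call neither the rate-limiting step. I assume the drain first order, so percentages carry from 2 mM to 1.0 mM.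

Joined to the late end, where the charge ends as target, the two drains leave 37.1% in the pool at 5.0 min and 57.6% onward. Less the 1.40% read in intermediate C and intermediate D, I commit to target at 56.2%.

The forecast also says target, at 50% (40% to 64%), below mine, holding that “A is consumed second order”.

The flask gives target at 56.5%.

    intermediate C ⇌ intermediate D (K = 1.80, k = 0.0250 s⁻¹)
    intermediate A ⇌ intermediate B (K = 0.190, k = 0.0380 s⁻¹)
    starting material → intermediate A (k = 0.00980 s⁻¹)
    intermediate A → intermediate C (k = 0.00590 s⁻¹)
    intermediate C → target (k = 0.210 s⁻¹)
    intermediate D ⇌ intermediate E (K = 0.450, k = 0.120 s⁻¹)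

In the flask intermediate A and intermediate B relax with a half-life of 2.91 s, far shorter than the 2.0 min of intermediate A by its step to intermediate C alone. At 5.0 min the flask's pool takes in 0.0310 min⁻¹ of the charge and passes on 0.0978 min⁻¹. In the neighbour flask read at 2.0 min, the same two rates are 0.181 min⁻¹ and 0.137 min⁻¹, and intermediate A holds most, at 41.3%.

The readings are calculated with constants of no real substance; noise was put on by code.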